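In a one-step world, where L meets X and simply becomes Z and J, a flask of L over solid D would be a matter of waiting, and two colleagues dispute whether this flask is such a world.

L 0.068 M; D 0.0680 M; time 2.5 d

    D ⇌ X, rate k1*(cs1 - [X]) while solid is left; crystals form when [X] > cs1 (cs1 = 3.1 mM, k1 = 0.00216 s⁻¹)
    L + X ⇌ Z + J (K2 = 1.2, k2 = 0.00514 L mol⁻¹ s⁻¹)
    Z ⇌ G (K3 = 1.2, k3 = 0.00134 s⁻¹)

1. part of the L gone at 2.5 d
2. the Z standing at 2.5 d, as a percentage of the L charged
3. the G standing at 2.5 d, as a percentage of the L charged

The first colleague holds the clock view: with solid left, X stands at its solubility, so L falls in pseudo-first-order fashion with a half-life of 0.503 d, and a run of 4.97 such half-lives should leave 96.8% of L gone.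

The second colleague answers that Z and J run back into L and X, so this flask must be reckoned as a balance, and my own reckoning follows that view. Let x be the concentration of L gone. Z and G relax with a half-life of 0.0784 h, far quicker than the run, so G stands at 1.2 times Z, while J equals x. The second step's balance then says that x times x, divided by the L left, equals a single concentration S, the saturated capacity 0.00818 M, which is the second step's constant times one plus the third step's constant times the solubility of X.

Solving gives x = 0.0199 M, or 29.2% of L. This takes 0.0230 M of D, less than the charge, so solid remains to hold X. Near this balance the forward and return steps together give a relaxation time of 2.98 h, and the run is 20.1 of these.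

The forecast, on the second colleague's side, gives 29.2% of L gone, 13.3% as Z and 15.9% as G, holding that “the flask should be at full equilibrium”.

The flask gives 29.2%, 13.3% and 15.9%. The clock view stands nearer to this flask early in the run than at its end: at 0.148 d, when the flask has 14.6% of its L gone, the clock reckons 18.4%. In this flask, J squared over the L left reads 0.00818 M, beside S at 0.00818 M. With S unchanged, the neighbour flask charged with 0.041 M of L should lose 0.0147 M, or 35.9% of its L, and the simulated neighbour stands at 35.8%.

The constants were set for the occasion; the run is a simulation.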